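The flavanone is cut at O1–C8a and C4–C4a. Ring A is a symmetrical 5,7-dioxygenated benzene whose adjacent carbons C8a and C4a carry O1 and the C4 carbonyl; these match the two reactive carbons of 3,5-bis(benzyloxy)benzyne. In one operation the aryne is O-arylated by the carbinol oxygen of an (S)-β-hydroxy ester and the resulting aryl anion captures the ester carbonyl, closing ring C with C2 untouched. The precursors are a 2-silylaryl triflate and methyl (3S)-3-(3-bromo-5-iodo-4-methoxyphenyl)-3-hydroxypropanoate, masked in the flask as its TMS ether. The iodide and bromide then carry the alkynyl (later Z-alkenyl) and prenyl side chains of ring B.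

Key step: step 7

Remark: C2 of the target is (S); C3 of 10 and C2 of 13 carry the same descriptor, because the carbinol C–O bond is never broken and the CIP order O > aryl > CH2 is the same in all three. Compounds 1, 6, 15 and 17 are taken as purchasable.

Step 1
Reactants: 1 3,5-bis(benzyloxy)phenol
Product: 2 3,5-bis(benzyloxy)-2-bromophenol
Conditions: NBS, CH2Cl2, −78 °C to 0 °C
Reagents that add atoms: N-bromosuccinimide, O=C1CCC(=O)N1Br
Why: Electrophilic aromatic bromination of a phenol; at low temperature in a non-polar solvent NBS is delivered through a hydrogen bond to the hydroxyl, so C2 (between OH and OBn) should react in preference to C4, and the minor 4-bromo isomer is removed by chromatography.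

Step 2
Reactants: 2 3,5-bis(benzyloxy)-2-bromophenol
Product: 5 3,5-bis(benzyloxy)-2-(trimethylsilyl)phenyl trifluoromethanesulfonate, via TMS ether 3 (not isolated), via lithium phenolate 4 (not isolated)
Conditions: HMDS, THF, 70 °C, evaporate; n-BuLi, THF, −78 °C; Tf2O, −78 °C to rt
Reagents that add atoms: hexamethyldisilazane, C[Si](C)(C)N[Si](C)(C)C; trifluoromethanesulfonic anhydride, O=S(=O)(OS(=O)(=O)C(F)(F)F)C(F)(F)F
Why: O-silylation, bromine–lithium exchange and anionic 1,3 O→C silyl migration (retro-Brook rearrangement) place the TMS group ortho to the phenolate, which Tf2O traps; this is the standard entry to Kobayashi aryne precursors, and the exchange at −78 °C outruns benzylic deprotonation of the benzyl ethers.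

Step 3
Reactants: 6 1-(3-bromo-4-hydroxyphenyl)ethan-1-one
Product: 7 1-(3-bromo-4-hydroxy-5-iodophenyl)ethan-1-one
Conditions: NIS, TsOH·H2O (cat.), MeCN, rt
Reagents that add atoms: N-iodosuccinimide, O=C1CCC(=O)N1I
Why: Acid-catalysed electrophilic iodination of a phenol; only the free position ortho to the hydroxyl (C5) is activated, and ring iodination is much faster than α-iodination of the methyl ketone at room temperature.

Step 4
Reactants: 7 1-(3-bromo-4-hydroxy-5-iodophenyl)ethan-1-one
Product: 8 1-(3-bromo-5-iodo-4-methoxyphenyl)ethan-1-one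
Conditions: MeI, K2CO3, DMF, rt
Reagents that add atoms: iodomethane, CI
Why: Williamson ether synthesis; the acidic 2,6-dihalophenoxide is O-methylated by MeI, and K2CO3 is too weak to enolise the methyl ketone.

Step 5
Reactants: 8 1-(3-bromo-5-iodo-4-methoxyphenyl)ethan-1-one
Product: 9 methyl 3-(3-bromo-5-iodo-4-methoxyphenyl)-3-oxopropanoate
Conditions: NaH, (MeO)2CO, THF, reflux; then aq. HCl
Reagents that add atoms: dimethyl carbonate, COC(=O)OC
Why: Crossed Claisen condensation; the sodium enolate of the methyl ketone is acylated by dimethyl carbonate and the reaction is driven by formation of the stabilised β-keto ester enolate, while the aryl bromide and iodide are inert to NaH.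

Step 6
Reactants: 9 methyl 3-(3-bromo-5-iodo-4-methoxyphenyl)-3-oxopropanoate
Product: 10 methyl (3S)-3-(3-bromo-5-iodo-4-methoxyphenyl)-3-hydroxypropanoate
Conditions: RuCl(p-cymene)[(S,S)-TsDPEN] (1 mol%), HCO2H/Et3N (5:2), DMF, 40 °C
Reagents that add atoms: none
Why: Noyori–Ikariya asymmetric transfer hydrogenation; the (S,S)-TsDPEN ruthenium hydride delivers hydride through the outer-sphere six-membered transition state with the aryl group held against the η6-cymene ligand, which should give the (S)-benzylic carbinol just as it gives (S)-1-arylethanols, the aryl halides are untouched by divalent ruthenium, and one recrystallisation would raise the enantiomeric purity if needed.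

Step 7
Reactants: 10 methyl (3S)-3-(3-bromo-5-iodo-4-methoxyphenyl)-3-hydroxypropanoate; 5 3,5-bis(benzyloxy)-2-(trimethylsilyl)phenyl trifluoromethanesulfonate
Product: 13 (2S)-5,7-bis(benzyloxy)-2-(3-bromo-5-iodo-4-methoxyphenyl)chroman-4-one, via TMS ether 11 (not isolated), via benzyne 12 (not isolated)
Conditions: HMDS, TMSCl (cat.), THF, 50 °C, evaporate; then 5 (1.3 equiv), KF (1.5 equiv), 18-crown-6, THF, 0 °C to rt; pH 7 buffer
Reagents that add atoms: none
Why: Proposed new method: the carbinol is first masked as TMS ether 11 so that no O–H proton is present; fluoride then cleaves the O–Si bond of 11 and the C–Si bond of 5 (with 1,2-loss of triflate, giving aryne 12), the alkoxide adds to the aryne carbon meta to the flanking benzyloxy group (O1–C8a), and the aryl anion, formed ortho to that group where induction stabilises it, attacks the methyl ester (C4–C4a) and expels methoxide, which the silyl groups still present convert into MeOSiMe3. The closest known reactions are the fluoride-mediated annulation of arynes with methyl salicylates to xanthones and the insertion of arynes into carboxylic acids to give ortho-hydroxyaryl ketones, which use the same O-arylation and acyl-capture sequence; new here is an aliphatic β-alkoxy ester as the partner. Ring C closes by a 6-exo-trig acyl substitution. No stereocentre is formed: C2 keeps the (S) configuration of 10 because only the bond from the carbinol oxygen to H (Si) reacts and the C–O bond is never broken. The step needs aryne regioselectivity, which the inductive distortion by the C3 benzyloxy group supplies, and the symmetry of the 3,5-pattern turns this single preference into the 5,7-dioxygenation. It also needs acyl capture to run ahead of proton quench, retro-aldol cleavage and base-induced opening of ring C, which the proton-free silyl-masked precursor, the gradual release of alkoxide at 0 °C and the internal silylation of methoxide are meant to secure.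

Step 8
Reactants: 13 (2S)-5,7-bis(benzyloxy)-2-(3-bromo-5-iodo-4-methoxyphenyl)chroman-4-one
Product: 14 (2S)-2-(3-bromo-5-iodo-4-methoxyphenyl)-5,7-dihydroxychroman-4-one
Conditions: BCl3, pentamethylbenzene, CH2Cl2, −78 °C; then H2O
Reagents that add atoms: none
Why: Lewis-acid debenzylation with a non-basic cation scavenger; BCl3 cleaves aryl benzyl ethers at −78 °C, pentamethylbenzene prevents C-benzylation of the electron-rich ring A, the halogen-flanked methyl ether, the aryl halides and C2 should be untouched at this temperature, and the step is placed here because the later alkenes and tertiary alcohol would not survive it.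

Step 9
Reactants: 14 (2S)-2-(3-bromo-5-iodo-4-methoxyphenyl)-5,7-dihydroxychroman-4-one; 15 2-methylbut-3-yn-2-ol
Product: 16 (2S)-2-[3-bromo-5-(3-hydroxy-3-methylbut-1-yn-1-yl)-4-methoxyphenyl]-5,7-dihydroxychroman-4-one
Conditions: Pd(PPh3)2Cl2, CuI, Et3N, DMF, rt
Reagents that add atoms: none
Why: Sonogashira coupling; oxidative addition of zerovalent palladium to the C–I bond is far faster than to the C–Br bond at room temperature, so only the iodide is alkynylated, and the mild amine base should not open ring C because the 7-phenoxide disfavours enolisation at C3.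

Step 10
Reactants: 16 (2S)-2-[3-bromo-5-(3-hydroxy-3-methylbut-1-yn-1-yl)-4-methoxyphenyl]-5,7-dihydroxychroman-4-one; 17 tributyl(3-methylbut-2-en-1-yl)stannane
Product: 18 (2S)-5,7-dihydroxy-2-[3-(3-hydroxy-3-methylbut-1-yn-1-yl)-4-methoxy-5-(3-methylbut-2-en-1-yl)phenyl]chroman-4-one
Conditions: Pd(PPh3)4, DMF, 90 °C
Reagents that add atoms: none
Why: Stille coupling of the remaining aryl bromide under neutral conditions; the allylpalladium intermediate should reductively eliminate at its less hindered terminus to give the linear 3-methylbut-2-enyl group, and the free phenols, the tertiary alkynol and the base-sensitive flavanone tolerate base-free conditions.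

Step 11
Reactants: 18 (2S)-5,7-dihydroxy-2-[3-(3-hydroxy-3-methylbut-1-yn-1-yl)-4-methoxy-5-(3-methylbut-2-en-1-yl)phenyl]chroman-4-one
Product: 19 (2S)-5,7-dihydroxy-2-{3-[(1Z)-3-hydroxy-3-methylbut-1-en-1-yl]-4-methoxy-5-(3-methylbut-2-en-1-yl)phenyl}chroman-4-one
Conditions: H2 (1 atm), Pd/CaCO3 poisoned with Pb(OAc)2, quinoline, EtOAc, rt
Reagents that add atoms: none
Why: Lindlar semihydrogenation; syn addition of H2 on the poisoned palladium surface gives the (Z)-alkene and should stop there, while the trisubstituted prenyl alkene, the aryl ketone and the benzylic C2–O bond are not reduced at 1 atm and room temperature.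

Compound list
1 | 3,5-bis(benzyloxy)phenol | Oc1cc(OCc2ccccc2)cc(OCc2ccccc2)c1 | starting material
2 | 3,5-bis(benzyloxy)-2-bromophenol | Oc1cc(OCc2ccccc2)cc(OCc2ccccc2)c1Br | intermediate
3 | [3,5-bis(benzyloxy)-2-bromophenoxy]trimethylsilane | C[Si](C)(C)Oc1cc(OCc2ccccc2)cc(OCc2ccccc2)c1Br | intermediate
4 | lithium 3,5-bis(benzyloxy)-2-(trimethylsilyl)phenolate | [Li+].[O-]c1cc(OCc2ccccc2)cc(OCc2ccccc2)c1[Si](C)(C)C | intermediate
5 | 3,5-bis(benzyloxy)-2-(trimethylsilyl)phenyl trifluoromethanesulfonate | C[Si](C)(C)c1c(OCc2ccccc2)cc(OCc2ccccc2)cc1OS(=O)(=O)C(F)(F)F | intermediate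
6 | 1-(3-bromo-4-hydroxyphenyl)ethan-1-one | CC(=O)c1ccc(O)c(Br)c1 | starting material
7 | 1-(3-bromo-4-hydroxy-5-iodophenyl)ethan-1-one | CC(=O)c1cc(Br)c(O)c(I)c1 | intermediate
8 | 1-(3-bromo-5-iodo-4-methoxyphenyl)ethan-1-one | COc1c(Br)cc(C(C)=O)cc1I | intermediate
9 | methyl 3-(3-bromo-5-iodo-4-methoxyphenyl)-3-oxopropanoate | COC(=O)CC(=O)c1cc(Br)c(OC)c(I)c1 | intermediate
10 | methyl (3S)-3-(3-bromo-5-iodo-4-methoxyphenyl)-3-hydroxypropanoate | COc1c(Br)cc([C@@H](O)CC(=O)OC)cc1I | intermediate
11 | methyl (3S)-3-(3-bromo-5-iodo-4-methoxyphenyl)-3-[(trimethylsilyl)oxy]propanoate | COc1c(Br)cc([C@@H](O[Si](C)(C)C)CC(=O)OC)cc1I | intermediate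
12 | 3,5-bis(benzyloxy)benzyne (1,2-didehydro-3,5-bis(benzyloxy)benzene) | C1#CC(OCc2ccccc2)=CC(OCc2ccccc2)=C1 | intermediate
13 | (2S)-5,7-bis(benzyloxy)-2-(3-bromo-5-iodo-4-methoxyphenyl)chroman-4-one | COc1c(Br)cc([C@@H]2CC(=O)c3c(OCc4ccccc4)cc(OCc4ccccc4)cc3O2)cc1I | intermediate
14 | (2S)-2-(3-bromo-5-iodo-4-methoxyphenyl)-5,7-dihydroxychroman-4-one | COc1c(Br)cc([C@@H]2CC(=O)c3c(O)cc(O)cc3O2)cc1I | intermediate
15 | 2-methylbut-3-yn-2-ol | CC(C)(O)C#C | starting material
16 | (2S)-2-[3-bromo-5-(3-hydroxy-3-methylbut-1-yn-1-yl)-4-methoxyphenyl]-5,7-dihydroxychroman-4-one | COc1c(Br)cc([C@@H]2CC(=O)c3c(O)cc(O)cc3O2)cc1C#CC(C)(C)O | intermediate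
17 | tributyl(3-methylbut-2-en-1-yl)stannane | CCCC[Sn](CCCC)(CCCC)CC=C(C)C | starting material
18 | (2S)-5,7-dihydroxy-2-[3-(3-hydroxy-3-methylbut-1-yn-1-yl)-4-methoxy-5-(3-methylbut-2-en-1-yl)phenyl]chroman-4-one | COc1c(CC=C(C)C)cc([C@@H]2CC(=O)c3c(O)cc(O)cc3O2)cc1C#CC(C)(C)O | intermediate
19 | (2S)-5,7-dihydroxy-2-{3-[(1Z)-3-hydroxy-3-methylbut-1-en-1-yl]-4-methoxy-5-(3-methylbut-2-en-1-yl)phenyl}chroman-4-one | COc1c(/C=C\C(C)(C)O)cc([C@@H]2CC(=O)c3c(O)cc(O)cc3O2)cc1CC=C(C)C | target

Total step count: 11. Longest linear sequence: 9 steps (steps 3 to 11, from 6); steps 1 and 2 form the convergent branch to 5.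

Steps most likely to fail

Step 7 (the new annulation). The aryl anion may be protonated before it reaches the ester, either by traces of protic material or by its own α-methylene followed by β-elimination of the aryloxide. The transient alkoxide may fragment by retro-aldol cleavage. Base left at the end may open ring C and erode the configuration at C2. The fallback uses only known reactions and sets out from keto ester 9 and phenol 1. Transfer hydrogenation of 9 with the enantiomeric catalyst RuCl(p-cymene)[(R,R)-TsDPEN] in HCO2H/Et3N would give methyl (3R)-3-(3-bromo-5-iodo-4-methoxyphenyl)-3-hydroxypropanoate F1. Mitsunobu etherification of this alcohol with phenol 1 (PPh3, DIAD, toluene, 0 °C) would form the C2–O1 bond with inversion, giving methyl (3S)-3-[3,5-bis(benzyloxy)phenoxy]-3-(3-bromo-5-iodo-4-methoxyphenyl)propanoate F2. Saponification (LiOH, THF/H2O, 0 °C) would give (3S)-3-[3,5-bis(benzyloxy)phenoxy]-3-(3-bromo-5-iodo-4-methoxyphenyl)propanoic acid F3. Intramolecular Friedel–Crafts acylation (TFAA, CH2Cl2, 0 °C) at either of the two equivalent positions ortho to the ether oxygen would close ring C and return to 13.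

Step 10 (prenyl Stille coupling). Transmetalation of the hindered prenylstannane may be slow enough for protodebromination to compete. Transfer through the γ-carbon may give the 1,1-dimethylallyl isomer. Prolonged heating may erode the configuration at C2. The fallback sets out from 16 and builds the prenyl group in two stages, which removes the α/γ question. Stille coupling with allyltributylstannane (Pd(PPh3)4, DMF, 80 °C) would give (2S)-5,7-dihydroxy-2-[3-(3-hydroxy-3-methylbut-1-yn-1-yl)-4-methoxy-5-(prop-2-en-1-yl)phenyl]chroman-4-one F4. Olefin cross-metathesis with excess 2-methylbut-2-ene (second-generation Hoveyda–Grubbs catalyst, RuCl2(H2IMes)(=CH-C6H4-2-OiPr), CH2Cl2, 40 °C) would then return to 18.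

Step 11 (semihydrogenation). The alkene may be reduced further to the saturated chain, the (Z)-alkene may isomerise to (E) on palladium, or tin and iodide residues from the earlier couplings may poison the catalyst and stall the reaction. The fallback sets out from 18 and replaces catalytic hydrogenation by a dissolving-metal reduction. Zinc dust activated with Cu(OAc)2 and AgNO3 in MeOH/H2O at rt reduces aryl- and hydroxyl-activated alkynes to cis-alkenes by electron transfer and protonation, and cannot reduce an isolated alkene. It would return directly to 19 and makes no new compound.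

Further compounds
F1 | step 7 | methyl (3R)-3-(3-bromo-5-iodo-4-methoxyphenyl)-3-hydroxypropanoate | COc1c(Br)cc([C@H](O)CC(=O)OC)cc1I
F2 | step 7 | methyl (3S)-3-[3,5-bis(benzyloxy)phenoxy]-3-(3-bromo-5-iodo-4-methoxyphenyl)propanoate | COc1c(Br)cc([C@@H](Oc2cc(OCc3ccccc3)cc(OCc3ccccc3)c2)CC(=O)OC)cc1I
F3 | step 7 | (3S)-3-[3,5-bis(benzyloxy)phenoxy]-3-(3-bromo-5-iodo-4-methoxyphenyl)propanoic acid | COc1c(Br)cc([C@@H](Oc2cc(OCc3ccccc3)cc(OCc3ccccc3)c2)CC(=O)O)cc1I
F4 | step 10 | (2S)-5,7-dihydroxy-2-[3-(3-hydroxy-3-methylbut-1-yn-1-yl)-4-methoxy-5-(prop-2-en-1-yl)phenyl]chroman-4-one | COc1c(CC=C)cc([C@@H]2CC(=O)c3c(O)cc(O)cc3O2)cc1C#CC(C)(C)O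
F0 | step 11 | none | none
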